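**Retrosynthetic overview**
- The only ring, the 36-membered lactone, is closed in the penultimate step by a two-fold Stille "stitching" that inserts C8=C9 between a C10 vinyl iodide and a C7 trienyl bromide; the C1–O–C35 ester is carried from the start as a phosphonopropanoate and extended to C7 by HWE olefination.
- Key disconnection C20–C21: nickel-catalysed decarboxylative radical acylation, in which a C20 radical from an N-acyloxyphthalimide is captured by an acyl–nickel species made from a C21 S-2-pyridyl thioester. It joins the C10–C20 tetraol half to the C21–C27 unit with C19 and C23 already set.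
- C27–C28 and C14–C15 are cut the same way (alkyl radical plus acyl–nickel), from a primary iodide and from an epoxide-derived iodohydrin.
- Both anti-1,3-diols (C17/C19 and C23/C25) come from the two enantiomers of one C2-symmetric diacid made by two-directional iridium-catalysed allylation of propane-1,3-diol. C13 comes from (S)-epichlorohydrin, C15 from a 1,3-syn reduction, C35 from (S)-2-isopropyloxirane.

Assumption: the target is the open-chain C21/C27 diketone as drawn (hemiketal tautomers count as the same compound), and (S)-epichlorohydrin, (S)-2-isopropyloxirane, (E)-(2-bromovinyl)trimethylsilane and glutaconaldehyde potassium salt are bought.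

Chain locants used below: C1 = ester carbonyl, C2–C11 = pentaene (methyl on C2), carbinols C13, C15, C17, C19, C23, C25, ketones C21 and C27, C28–C34 = heptamethylene, C35 = isopropyl carbinol. TBS = tert-butyldimethylsilyl, TES = triethylsilyl, SPy = pyridin-2-ylsulfanyl.

**Step 1**
Reactants: 1 propane-1,3-diol; 2 allyl acetate
Product: 3 (4S,6S)-nona-1,8-diene-4,6-diol
Conditions: [Ir(cod)Cl]2 (5 mol %), (S)-Cl,MeO-BIPHEP (10 mol %; the ligand enantiomer that gives the S,S diol), 4-chloro-3-nitrobenzoic acid (20 mol %), Cs2CO3 (40 mol %), 2 (10 equiv), 1,4-dioxane, 90 °C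
Reagents that add atoms: none
Why: Krische two-directional transfer-hydrogenative carbonyl allylation from the alcohol oxidation level; the cyclometallated π-allyliridium catalyst sets both carbinol centres under catalyst control, and the double addition amplifies the selectivity to give the C2-symmetric anti diol essentially enantiopure.

**Step 2**
Reactants: 3 (4S,6S)-nona-1,8-diene-4,6-diol
Product: 4 (4S,6S)-4,6-bis(TBS-oxy)nona-1,8-diene
Conditions: TBSCl (2.5 equiv), imidazole (5 equiv), DMF, rt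
Reagents that add atoms: tert-butyldimethylsilyl chloride, CC(C)(C)[Si](C)(C)Cl
Why: Standard silyl ether formation protects both carbinols for the oxidative cleavage and leaves the stereocentres untouched.

**Step 3**
Reactants: 4 (4S,6S)-4,6-bis(TBS-oxy)nona-1,8-diene
Product: 5 (3R,5R)-3,5-bis(TBS-oxy)heptanedioic acid
Conditions: RuCl3 hydrate (5 mol %), NaIO4 (10 equiv), CCl4/MeCN/H2O (2:2:3), rt
Reagents that add atoms: sodium periodate, [Na+].[O-]I(=O)(=O)=O; water, O
Why: Sharpless RuO4 oxidative cleavage takes both terminal alkenes directly to carboxylic acids; the silyl ethers survive and the descriptors change only through CIP priorities.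

**Step 4**
Reactants: 5 (3R,5R)-3,5-bis(TBS-oxy)heptanedioic acid
Product: 6 S,S'-di(pyridin-2-yl) (3R,5R)-3,5-bis(TBS-oxy)heptanebis(thioate)
Conditions: 2,2'-dipyridyl disulfide (2.4 equiv), PPh3 (2.4 equiv), CH2Cl2, rt
Reagents that add atoms: 2,2'-dipyridyl disulfide, c1ccc(nc1)SSc1ccccn1
Why: Mukaiyama redox condensation (Corey–Nicolaou thioester formation) activates both acids under neutral conditions, so the β-silyloxy groups do not eliminate.

**Step 5**
Reactants: 1 propane-1,3-diol; 2 allyl acetate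
Product: 7 (4R,6R)-nona-1,8-diene-4,6-diol
Conditions: [Ir(cod)Cl]2 (5 mol %), (R)-Cl,MeO-BIPHEP (10 mol %), 4-chloro-3-nitrobenzoic acid (20 mol %), Cs2CO3 (40 mol %), 2 (10 equiv), 1,4-dioxane, 90 °C
Reagents that add atoms: none
Why: The same Krische two-directional allylation with the antipodal ligand sets the C23 and C25 carbinols as the enantiomeric C2-symmetric anti diol.

**Step 6**
Reactants: 7 (4R,6R)-nona-1,8-diene-4,6-diol
Product: 8 (4R,6R)-4,6-bis(TBS-oxy)nona-1,8-diene
Conditions: TBSCl (2.5 equiv), imidazole (5 equiv), DMF, rt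
Reagents that add atoms: tert-butyldimethylsilyl chloride, CC(C)(C)[Si](C)(C)Cl
Why: Standard silylation, as in step 2.

**Step 7**
Reactants: 8 (4R,6R)-4,6-bis(TBS-oxy)nona-1,8-diene
Product: 9 (3S,5S)-3,5-bis(TBS-oxy)heptanedioic acid
Conditions: RuCl3 hydrate (5 mol %), NaIO4 (10 equiv), CCl4/MeCN/H2O (2:2:3), rt
Reagents that add atoms: sodium periodate, [Na+].[O-]I(=O)(=O)=O; water, O
Why: Sharpless RuO4 cleavage of both vinyl groups gives the C21–C27 diacid.

**Step 8**
Reactants: 9 (3S,5S)-3,5-bis(TBS-oxy)heptanedioic acid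
Product: 10 S,S'-di(pyridin-2-yl) (3S,5S)-3,5-bis(TBS-oxy)heptanebis(thioate)
Conditions: 2,2'-dipyridyl disulfide (2.4 equiv), PPh3 (2.4 equiv), CH2Cl2, rt
Reagents that add atoms: 2,2'-dipyridyl disulfide, c1ccc(nc1)SSc1ccccn1
Why: Mukaiyama redox condensation gives the C2-symmetric bis-acyl donor whose two thioesters are homotopic.

**Step 9**
Reactants: 11 (E)-(2-bromovinyl)trimethylsilane; 12 (S)-epichlorohydrin
Product: 15 (S)-2-[(2E)-3-(trimethylsilyl)prop-2-en-1-yl]oxirane, via vinyl Grignard reagent 13 (not isolated), via chlorohydrin alkoxide 14 (not isolated)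
Conditions: Mg, THF, 45 °C; CuI (10 mol %), 12, −40 → −20 °C; then 2 M aq. NaOH, rt (one pot)
Reagents that add atoms: none
Why: Copper-catalysed Grignard opening at the unsubstituted epoxide carbon followed by Williamson closure onto CH2Cl; the C13–O bond is never broken, so the S centre is kept, and the alkenyl Grignard keeps its E geometry.

**Step 10**
Reactants: 15 (S)-2-[(2E)-3-(trimethylsilyl)prop-2-en-1-yl]oxirane; 6 S,S'-di(pyridin-2-yl) (3R,5R)-3,5-bis(TBS-oxy)heptanebis(thioate)
Product: 17 S-(pyridin-2-yl) (3R,5R,9S,11E)-3,5-bis(TBS-oxy)-9-hydroxy-7-oxo-12-(trimethylsilyl)dodec-11-enethioate, via iodohydrin 16 (not isolated)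
Conditions: Et3N·HI (1.2 equiv), DMPU, rt, 1 h; then 6 (3 equiv, excess recovered), NiBr2(dme) (10 mol %), 4,4'-di-tert-butyl-2,2'-bipyridine (12 mol %), Mn (3 equiv), DMPU/THF, rt
Reagents that add atoms: none
Why: Proposed new method: triethylammonium iodide opens the terminal epoxide at CH2 to iodohydrin 16 (C13 stays S), low-valent nickel turns the primary iodide into the β-hydroxyalkyl radical at C14, and this is captured by the acyl–nickel species from one of the two homotopic thioesters of 6 to give the β-hydroxy ketone by reductive elimination (a reductive aldol surrogate); the closest known reactions are the nickel-catalysed reductive coupling of epoxides with aryl halides under iodide co-catalysis and the nickel-catalysed cross-electrophile ketone synthesis from alkyl iodides and S-2-pyridyl thioesters.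

**Step 11**
Reactants: 17 the C13-hydroxy C15-ketone thioester
Product: 18 S-(pyridin-2-yl) (3R,5S,7S,9S,11E)-3,5-bis(TBS-oxy)-7,9-dihydroxy-12-(trimethylsilyl)dodec-11-enethioate
Conditions: catecholborane (4 equiv), THF, −10 °C; then MeOH, aq. sodium potassium tartrate
Reagents that add atoms: none
Why: Evans catecholborane 1,3-syn reduction; the C13 alkoxyborane chelates the ketone and hydride adds to the chair chelate to set C15 syn to C13 (and so syn to C17), while the thioester and vinylsilane are not reduced at this temperature.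

**Step 12**
Reactants: 18 the C13,C15 syn-diol thioester
Product: 19 S-(pyridin-2-yl) 3,5-bis(TBS-oxy)-7,9-bis(TES-oxy)-12-(trimethylsilyl)dodec-11-enethioate (stereocentres and alkene as in 18)
Conditions: TESOTf (2.5 equiv), 2,6-lutidine (4 equiv), CH2Cl2, −78 °C
Reagents that add atoms: triethylsilyl trifluoromethanesulfonate, CC[Si](CC)(CC)OS(=O)(=O)C(F)(F)F
Why: Silylation caps the diol so that neither hydroxyl can trap the β-silyl cation in the later iododesilylation; the thioester tolerates the non-nucleophilic base.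

**Step 13**
Reactants: 19 the bis-TES bis-TBS thioester
Product: 20 1,3-dioxoisoindolin-2-yl 3,5-bis(TBS-oxy)-7,9-bis(TES-oxy)-12-(trimethylsilyl)dodec-11-enoate (stereocentres and alkene as in 18)
Conditions: N-hydroxyphthalimide (1.5 equiv), AgOTf (1.2 equiv), 2,6-lutidine (1.5 equiv), CH2Cl2/MeCN, 0 °C → rt, dark
Reagents that add atoms: N-hydroxyphthalimide, ON1C(=O)c2ccccc2C1=O
Why: Gerlach-type silver-assisted acyl transfer; AgOTf activates the 2-pyridyl thioester and removes the thiolate as its silver salt, so the N-hydroxyimide oxygen is acylated irreversibly to give the redox-active ester.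

**Step 14 (key step)**
Reactants: 20 the C10–C20 N-acyloxyphthalimide; 10 S,S'-di(pyridin-2-yl) (3S,5S)-3,5-bis(TBS-oxy)heptanebis(thioate)
Product: 21 S-(pyridin-2-yl) thioester of the C10–C27 chain: C10=C11 E-vinylsilane, TES ethers at C13 and C15, TBS ethers at C17, C19, C23 and C25, ketone at C21, thioester carbonyl at C27 (all carbinol centres as in 37)
Conditions: 10 (3 equiv, excess recovered), NiBr2(dme) (10 mol %), 4,4'-di-tert-butyl-2,2'-bipyridine (10 mol %), Zn (2 equiv), DMA/THF (1:1), rt; aq. NH4Cl work-up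
Reagents that add atoms: none
Why: Nickel-catalysed decarboxylative cross-electrophile ketone synthesis (redox-active ester plus S-2-pyridyl thioester); single-electron reduction of the N-acyloxyphthalimide releases CO2 and the primary C20 radical, which the acyl–nickel species from one thioester of 10 captures and reductively eliminates as the C20–C21 bond, so the C19 and C23 carbinols flanking the new ketone are carried in already set and no 1,5-induction is needed.

**Step 15**
Reactants: 22 1-bromo-6-chlorohexane; 23 (S)-2-(propan-2-yl)oxirane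
Product: 25 (R)-10-chloro-2-methyldecan-3-ol, via 6-chlorohexylmagnesium bromide 24 (not isolated)
Conditions: Mg, THF, rt; CuI (10 mol %), 23, −30 → 0 °C; then H2O
Reagents that add atoms: none
Why: The Grignard reagent forms only at the C–Br bond and copper-catalysed epoxide opening occurs at CH2, so the C35 centre is untouched (S epoxide to R alcohol is a CIP change only).

**Step 16**
Reactants: 25 (R)-10-chloro-2-methyldecan-3-ol; 26 2-bromopropanoyl bromide (racemic)
Product: 27 (3R)-10-chloro-2-methyldecan-3-yl 2-bromopropanoate (both epimers at the bromine-bearing carbon)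
Conditions: 26 (1.3 equiv), pyridine (2 equiv), DMAP (5 mol %), CH2Cl2, 0 °C → rt
Reagents that add atoms: none
Why: Acylation of the hindered secondary alcohol with an acid bromide installs C1, C2 and the C2 methyl as the future lactone ester.

**Step 17**
Reactants: 27 the 2-bromopropanoate
Product: 28 (3R)-10-chloro-2-methyldecan-3-yl 2-(diethoxyphosphoryl)propanoate (both epimers at the phosphorus-bearing carbon)
Conditions: P(OEt)3 (3 equiv), neat, 130 °C, EtBr distilled off
Reagents that add atoms: triethyl phosphite, CCOP(OCC)OCC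
Why: Michaelis–Arbuzov reaction at the activated α-bromo ester; the unactivated primary chloride is much slower at this temperature.

**Step 18**
Reactants: 28 the chloro phosphonate
Product: 29 (3R)-10-iodo-2-methyldecan-3-yl 2-(diethoxyphosphoryl)propanoate
Conditions: NaI (5 equiv), acetone, reflux
Reagents that add atoms: sodium iodide, [Na+].[I-]
Why: Finkelstein exchange gives the primary iodide needed as radical precursor.

**Step 19**
Reactants: 21 the C10–C27 keto thioester; 29 the C28–C35 iodo phosphonate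
Product: 30 C10–C35 diketone: as 21, with C27 now a ketone bonded to the C28–C34 chain and C35 carrying the 2-(diethoxyphosphoryl)propanoate ester
Conditions: 29 (1.5 equiv), NiBr2(dme) (15 mol %), 4,4'-di-tert-butyl-2,2'-bipyridine (15 mol %), Mn (3 equiv), DMA/THF, rt
Reagents that add atoms: none
Why: Nickel-catalysed reductive cross-electrophile acylation; the primary C28 radical from the iodide is captured by the acyl–nickel species of the thioester to form the C27 ketone, and the phosphonate, ketone and silyl ethers are inert (adding Cp2ZrCl2 is a known accelerating variant).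

**Step 20**
Reactants: 30 the C10–C35 vinylsilane
Product: 31 the corresponding (E)-C10 vinyl iodide (otherwise as 30)
Conditions: NIS (1.3 equiv), HFIP, 0 °C, 10 min, dark; aq. Na2S2O3
Reagents that add atoms: N-iodosuccinimide, O=C1CCC(=O)N1I
Why: Ipso-iododesilylation through the β-silyl cation proceeds with retention of the E geometry, and all nearby oxygens are silylated so none can trap the cation.

**Step 21**
Reactants: 32 glutaconaldehyde potassium salt
Product: 33 (2E,4E)-5-bromopenta-2,4-dienal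
Conditions: PPh3, Br2, CH2Cl2, 0 °C; then 32, 0 °C → rt
Reagents that add atoms: bromine, BrBr
Why: Deoxybromination of the vinylogous carboxylate with Ph3PBr2 gives the bromodienal, which equilibrates to the E,E isomer.

**Step 22**
Reactants: 31 the vinyl iodide phosphonate; 33 (2E,4E)-5-bromopenta-2,4-dienal
Product: 34 seco bis-halide: as 31, with the C35 ester now the (2E,4E,6E)-7-bromo-2-methylhepta-2,4,6-trienoate
Conditions: 33 (1.5 equiv), LiCl (3 equiv), DBU (1.5 equiv), MeCN/THF, 0 °C, dark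
Reagents that add atoms: none
Why: Masamune–Roush Horner–Wadsworth–Emmons olefination gives the E trisubstituted C2=C3 enoate under conditions mild enough for the β-silyloxy ketones.

**Step 23**
Reactants: 34 the seco bis-halide
Product: 36 hexasilyl macrolactone (37 with TES ethers at C13 and C15 and TBS ethers at C17, C19, C23 and C25), via dienylstannane 35 (not isolated)
Conditions: (E)-1,2-bis(tributylstannyl)ethene (1.1 equiv), Pd(MeCN)2Cl2 (20 mol %), iPr2NEt, DMF/THF (1:1), 1 mM, rt, dark
Reagents that add atoms: (E)-1,2-bis(tributylstannyl)ethene, CCCC[Sn](CCCC)(CCCC)/C=C/[Sn](CCCC)(CCCC)CCCC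
Why: Two-fold Stille "stitching"; the more reactive vinyl iodide couples first to give dienylstannane 35, which then closes the 36-membered ring onto the trienyl bromide with retention at every alkene to complete the all-E pentaene.

**Step 24**
Reactants: 36 the hexasilyl macrolactone
Product: 37 CNP0167014.1
Conditions: HF·pyridine, excess pyridine, THF, 0 °C → rt, plastic vessel, dark; pH 7 buffer quench
Reagents that add atoms: none
Why: Buffered fluoride desilylation removes the two TES and four TBS ethers without acid strong enough to dehydrate the β-hydroxy ketones, ketalise C21 or C27, or isomerise the pentaene.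

**Compound list**
1 | propane-1,3-diol | OCCCO | starting material
2 | allyl acetate | CC(=O)OCC=C | starting material
3 | (4S,6S)-nona-1,8-diene-4,6-diol | C=CC[C@H](O)C[C@@H](O)CC=C | intermediate
4 | (4S,6S)-4,6-bis(TBS-oxy)nona-1,8-diene | C=CC[C@H](O[Si](C)(C)C(C)(C)C)C[C@@H](O[Si](C)(C)C(C)(C)C)CC=C | intermediate
5 | (3R,5R)-3,5-bis(TBS-oxy)heptanedioic acid | OC(=O)C[C@H](O[Si](C)(C)C(C)(C)C)C[C@@H](O[Si](C)(C)C(C)(C)C)CC(=O)O | intermediate
6 | S,S'-di(pyridin-2-yl) (3R,5R)-3,5-bis(TBS-oxy)heptanebis(thioate) | O=C(Sc1ccccn1)C[C@H](O[Si](C)(C)C(C)(C)C)C[C@@H](O[Si](C)(C)C(C)(C)C)CC(=O)Sc1ccccn1 | intermediate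
7 | (4R,6R)-nona-1,8-diene-4,6-diol | C=CC[C@@H](O)C[C@H](O)CC=C | intermediate
8 | (4R,6R)-4,6-bis(TBS-oxy)nona-1,8-diene | C=CC[C@@H](O[Si](C)(C)C(C)(C)C)C[C@H](O[Si](C)(C)C(C)(C)C)CC=C | intermediate
9 | (3S,5S)-3,5-bis(TBS-oxy)heptanedioic acid | OC(=O)C[C@@H](O[Si](C)(C)C(C)(C)C)C[C@H](O[Si](C)(C)C(C)(C)C)CC(=O)O | intermediate
10 | S,S'-di(pyridin-2-yl) (3S,5S)-3,5-bis(TBS-oxy)heptanebis(thioate) | O=C(Sc1ccccn1)C[C@@H](O[Si](C)(C)C(C)(C)C)C[C@H](O[Si](C)(C)C(C)(C)C)CC(=O)Sc1ccccn1 | intermediate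
11 | (E)-(2-bromovinyl)trimethylsilane | C[Si](C)(C)/C=C/Br | starting material
12 | (S)-epichlorohydrin | C1[C@H](O1)CCl | starting material
13 | (E)-[2-(trimethylsilyl)ethenyl]magnesium bromide | C[Si](C)(C)/C=C/[Mg]Br | intermediate
14 | (2S,4E)-1-chloro-5-(trimethylsilyl)pent-4-en-2-ol (present as its bromomagnesium alkoxide) | C[Si](C)(C)/C=C/C[C@H](O)CCl | intermediate
15 | (S)-2-[(2E)-3-(trimethylsilyl)prop-2-en-1-yl]oxirane | C[Si](C)(C)/C=C/C[C@H]1CO1 | intermediate
16 | (2S,4E)-1-iodo-5-(trimethylsilyl)pent-4-en-2-ol | C[Si](C)(C)/C=C/C[C@H](O)CI | intermediate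
17 | S-(pyridin-2-yl) (3R,5R,9S,11E)-3,5-bis(TBS-oxy)-9-hydroxy-7-oxo-12-(trimethylsilyl)dodec-11-enethioate | C[Si](C)(C)/C=C/C[C@H](O)CC(=O)C[C@H](O[Si](C)(C)C(C)(C)C)C[C@@H](O[Si](C)(C)C(C)(C)C)CC(=O)Sc1ccccn1 | intermediate
18 | S-(pyridin-2-yl) (3R,5S,7S,9S,11E)-3,5-bis(TBS-oxy)-7,9-dihydroxy-12-(trimethylsilyl)dodec-11-enethioate | C[Si](C)(C)/C=C/C[C@H](O)C[C@H](O)C[C@H](O[Si](C)(C)C(C)(C)C)C[C@@H](O[Si](C)(C)C(C)(C)C)CC(=O)Sc1ccccn1 | intermediate
19 | bis-TES ether of 18 (C10–C20 segment plus thioester carbon) | C[Si](C)(C)/C=C/C[C@H](O[Si](CC)(CC)CC)C[C@H](O[Si](CC)(CC)CC)C[C@H](O[Si](C)(C)C(C)(C)C)C[C@@H](O[Si](C)(C)C(C)(C)C)CC(=O)Sc1ccccn1 | intermediate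
20 | N-acyloxyphthalimide (1,3-dioxoisoindolin-2-yl ester) corresponding to 19 | C[Si](C)(C)/C=C/C[C@H](O[Si](CC)(CC)CC)C[C@H](O[Si](CC)(CC)CC)C[C@H](O[Si](C)(C)C(C)(C)C)C[C@@H](O[Si](C)(C)C(C)(C)C)CC(=O)ON1C(=O)c2ccccc2C1=O | intermediate
21 | C10–C27 S-(pyridin-2-yl) thioester: E-vinylsilane, 13,15-bis(TES-oxy), 17,19,23,25-tetrakis(TBS-oxy), 21-oxo | C[Si](C)(C)/C=C/C[C@H](O[Si](CC)(CC)CC)C[C@H](O[Si](CC)(CC)CC)C[C@H](O[Si](C)(C)C(C)(C)C)C[C@@H](O[Si](C)(C)C(C)(C)C)CC(=O)C[C@@H](O[Si](C)(C)C(C)(C)C)C[C@H](O[Si](C)(C)C(C)(C)C)CC(=O)Sc1ccccn1 | intermediate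
22 | 1-bromo-6-chlorohexane | ClCCCCCCBr | starting material
23 | (S)-2-(propan-2-yl)oxirane | C1[C@H](C(C)C)O1 | starting material
24 | 6-chlorohexylmagnesium bromide | ClCCCCCC[Mg]Br | intermediate
25 | (R)-10-chloro-2-methyldecan-3-ol | ClCCCCCCC[C@H](C(C)C)O | intermediate
26 | 2-bromopropanoyl bromide | CC(Br)C(=O)Br | starting material
27 | (3R)-10-chloro-2-methyldecan-3-yl 2-bromopropanoate | ClCCCCCCC[C@H](C(C)C)OC(=O)C(C)Br | intermediate
28 | (3R)-10-chloro-2-methyldecan-3-yl 2-(diethoxyphosphoryl)propanoate | ClCCCCCCC[C@H](C(C)C)OC(=O)C(C)P(=O)(OCC)OCC | intermediate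
29 | (3R)-10-iodo-2-methyldecan-3-yl 2-(diethoxyphosphoryl)propanoate | ICCCCCCC[C@H](C(C)C)OC(=O)C(C)P(=O)(OCC)OCC | intermediate
30 | C10–C35 diketone phosphonate with C10 vinylsilane | C[Si](C)(C)/C=C/C[C@H](O[Si](CC)(CC)CC)C[C@H](O[Si](CC)(CC)CC)C[C@H](O[Si](C)(C)C(C)(C)C)C[C@@H](O[Si](C)(C)C(C)(C)C)CC(=O)C[C@@H](O[Si](C)(C)C(C)(C)C)C[C@H](O[Si](C)(C)C(C)(C)C)CC(=O)CCCCCCC[C@H](C(C)C)OC(=O)C(C)P(=O)(OCC)OCC | intermediate
31 | C10–C35 diketone phosphonate with (E)-C10 vinyl iodide | I/C=C/C[C@H](O[Si](CC)(CC)CC)C[C@H](O[Si](CC)(CC)CC)C[C@H](O[Si](C)(C)C(C)(C)C)C[C@@H](O[Si](C)(C)C(C)(C)C)CC(=O)C[C@@H](O[Si](C)(C)C(C)(C)C)C[C@H](O[Si](C)(C)C(C)(C)C)CC(=O)CCCCCCC[C@H](C(C)C)OC(=O)C(C)P(=O)(OCC)OCC | intermediate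
32 | glutaconaldehyde potassium salt | [K+].[O-]/C=C/C=C/C=O | starting material
33 | (2E,4E)-5-bromopenta-2,4-dienal | Br/C=C/C=C/C=O | intermediate
34 | seco bis-halide: C10 vinyl iodide and C35 (2E,4E,6E)-7-bromo-2-methylhepta-2,4,6-trienoate | I/C=C/C[C@H](O[Si](CC)(CC)CC)C[C@H](O[Si](CC)(CC)CC)C[C@H](O[Si](C)(C)C(C)(C)C)C[C@@H](O[Si](C)(C)C(C)(C)C)CC(=O)C[C@@H](O[Si](C)(C)C(C)(C)C)C[C@H](O[Si](C)(C)C(C)(C)C)CC(=O)CCCCCCC[C@H](C(C)C)OC(=O)/C(C)=C/C=C/C=C/Br | intermediate
35 | C8 (1E,3E)-dienylstannane with C7 trienyl bromide | CCCC[Sn](CCCC)(CCCC)/C=C/C=C/C[C@H](O[Si](CC)(CC)CC)C[C@H](O[Si](CC)(CC)CC)C[C@H](O[Si](C)(C)C(C)(C)C)C[C@@H](O[Si](C)(C)C(C)(C)C)CC(=O)C[C@@H](O[Si](C)(C)C(C)(C)C)C[C@H](O[Si](C)(C)C(C)(C)C)CC(=O)CCCCCCC[C@H](C(C)C)OC(=O)/C(C)=C/C=C/C=C/Br | intermediate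
36 | hexasilyl macrolactone (13,15-bis-TES, 17,19,23,25-tetrakis-TBS ether of 37) | C\C1=C/C=C/C=C/C=C/C=C/C[C@H](O[Si](CC)(CC)CC)C[C@H](O[Si](CC)(CC)CC)C[C@H](O[Si](C)(C)C(C)(C)C)C[C@@H](O[Si](C)(C)C(C)(C)C)CC(=O)C[C@@H](O[Si](C)(C)C(C)(C)C)C[C@H](O[Si](C)(C)C(C)(C)C)CC(=O)CCCCCCC[C@H](C(C)C)OC1=O | intermediate
37 | CNP0167014.1, (3E,5E,7E,9E,11E,14S,16S,18S,20R,24S,26S,36R)-14,16,18,20,24,26-hexahydroxy-3-methyl-36-(propan-2-yl)-1-oxacyclohexatriaconta-3,5,7,9,11-pentaene-2,22,28-trione | C\C1=C/C=C/C=C/C=C/C=C/C[C@H](O)C[C@H](O)C[C@H](O)C[C@@H](O)CC(=O)C[C@@H](O)C[C@H](O)CC(=O)CCCCCCC[C@H](C(C)C)OC1=O | target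

**Step count**
Total: 24 steps. Longest linear sequence: 14 steps (1–4, 10–14, 19, 20, 22–24).

**Three steps most likely to fail**

Step 10 (epoxide plus thioester reductive acylation, untested combination). The fallback sets out from chlorohydrin 14, isolated by aqueous work-up of step 9 before the NaOH stage, and from 6, and comes back at 17. It replaces the nickel radical coupling by polar organolithium chemistry: 14 is deprotonated with n-BuLi at −78 °C and reductively lithiated with lithium naphthalenide to the β-oxido alkyllithium, dilithium (2R,4E)-1-lithio-5-(trimethylsilyl)pent-4-en-2-olate F1. This is stable to β-elimination at −78 °C and is added to excess 6, where the chelated tetrahedral intermediate of the 2-pyridyl thioester (Mukaiyama ketone synthesis) stops at the ketone and gives 17 on work-up.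

Step 14 (decarboxylative C20–C21 coupling between two heavily silylated halves). The fallback sets out from 20 and comes back at 21, forming the C–C bond by two-electron palladium/organozinc chemistry instead. Visible-light iododecarboxylation of 20 (LiI, catalytic PPh3, blue light) gives the C10–C20 primary iodide F2. Zinc insertion (Zn, LiCl, THF) gives the C10–C20 alkylzinc iodide F3. Fukuyama coupling of F3 with excess 10 (PdCl2(PPh3)2, toluene/THF) gives 21.

Step 23 (one-pot double Stille macrocyclisation). The fallback sets out from 31 and 33 and comes back at 36, closing the ring at C2=C3 by olefination instead of at the polyene by Stille coupling. Stille coupling of 33 with excess (E)-1,2-bis(tributylstannyl)ethene gives (2E,4E,6E)-7-(tributylstannyl)hepta-2,4,6-trienal F4. Stille coupling of F4 with vinyl iodide 31 (Pd2(dba)3, AsPh3, DMF) gives the seco C3 tetraenal phosphonate F5. Intramolecular Horner–Wadsworth–Emmons macrocyclisation of F5 (LiCl, DBU, MeCN, high dilution) gives 36.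

**Further compounds**
F1 | step 10 | dilithium (2R,4E)-1-lithio-5-(trimethylsilyl)pent-4-en-2-olate | C[Si](C)(C)/C=C/C[C@H](O[Li])C[Li]
F2 | step 14 | C10–C20 primary iodide (13,15-bis-TES, 17,19-bis-TBS, E-vinylsilane) | C[Si](C)(C)/C=C/C[C@H](O[Si](CC)(CC)CC)C[C@H](O[Si](CC)(CC)CC)C[C@H](O[Si](C)(C)C(C)(C)C)C[C@@H](O[Si](C)(C)C(C)(C)C)CI
F3 | step 14 | C10–C20 alkylzinc iodide | C[Si](C)(C)/C=C/C[C@H](O[Si](CC)(CC)CC)C[C@H](O[Si](CC)(CC)CC)C[C@H](O[Si](C)(C)C(C)(C)C)C[C@@H](O[Si](C)(C)C(C)(C)C)C[Zn]I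
F4 | step 23 | (2E,4E,6E)-7-(tributylstannyl)hepta-2,4,6-trienal | CCCC[Sn](CCCC)(CCCC)/C=C/C=C/C=C/C=O
F5 | step 23 | seco C3 tetraenal with C35 2-(diethoxyphosphoryl)propanoate | O=C/C=C/C=C/C=C/C=C/C[C@H](O[Si](CC)(CC)CC)C[C@H](O[Si](CC)(CC)CC)C[C@H](O[Si](C)(C)C(C)(C)C)C[C@@H](O[Si](C)(C)C(C)(C)C)CC(=O)C[C@@H](O[Si](C)(C)C(C)(C)C)C[C@H](O[Si](C)(C)C(C)(C)C)CC(=O)CCCCCCC[C@H](C(C)C)OC(=O)C(C)P(=O)(OCC)OCC
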